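In every flask, target and what we call the unfilled fraction add to one. The unfilled fraction is the part of the charge not yet read as target.

| flask | starting material | solid reagent | initiator | remark | time |
|---|---|---|---|---|---|
| violet | 0.028 M | 1.1 equiv | 1 mol% | run made earlier |  |
| ochre | 0.13 M | 1.1 equiv | 1 mol% | run made earlier |  |
| Wednesday's | 0.040 M | 1.10 equiv | 1 mol% |  | 50 min |
| Saturday's | 0.060 M | 1.10 equiv | 1 mol% |  | 50 min |
| Sunday's | 0.080 M | 1.10 equiv | 1 mol% |  | 50 min |
| Thursday's | 0.12 M | 1.10 equiv | 1 mol% |  | 50 min |
| Tuesday's | 0.20 M | 1.10 equiv | 1 mol% |  | 50 min |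

| run | time / min | target / % |
|---|---|---|
| violet | 4.00 | 3.9 |
| violet | 8.00 | 14.2 |
| violet | 12.0 | 21.5 |
| violet | 15.0 | 26.4 |
| violet | 20.0 | 35.0 |
| violet | 25.0 | 42.9 |
| ochre | 4.00 | 1.7 |
| ochre | 8.00 | 5.9 |
| ochre | 12.0 | 12.2 |
| ochre | 15.0 | 17.9 |
| ochre | 20.0 | 27.5 |
| ochre | 25.0 | 37.2 |

(readings scatter by 0.5 percentage points)

- at the start none of the solid reagent is in solution
- a reading or a percentage of target counts all its forms, free or not
- the concentration of target that is asked is that of its free form alone
- "hardly changes" means that all values lie within two and a half points (for a concentration: within two and a half percent of the largest)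

* [target] (only what is free in solution) at the end for Wednesday's, Saturday's, Sunday's, Thursday's, Tuesday's, in this order
* how the row runs (falls, then rises / hardly changes / falls all the way / rises all the way / rises, then falls)

As a first estimate, we treat the late fall of the unfilled fraction as a first-order decay. We take the logarithm of its fall from 15.0 min to 25.0 min, divided by that interval:

violet: 0.0254 min⁻¹

ochre: 0.0268 min⁻¹

The ochre charge is 4.64 times the violet one, yet these two values stand close. So we carry their mean, 0.0261 min⁻¹, as the unfilled decay constant, an apparent pseudo-first-order constant.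

One objection is that the ochre run has no such constant early. Between 4.00 min and 8.00 min it gives 0.0109 min⁻¹, lower than its late value. Even late, its reading climbs, from 0.0249 min⁻¹ between 15.0 min and 20.0 min to 0.0287 min⁻¹ between 20.0 min and 25.0 min, so for the ochre run 0.0261 min⁻¹ is an average over a window and not a steady constant. So we don't start from zero time. We start from each run's own reading at 25.0 min, which already holds its slow beginning, and run on to 50 min:

violet target fraction: 70.3%

ochre target fraction: 67.3%

A second objection is that one fraction for the whole row ignores this slip with charge. We therefore let the fraction fall with the logarithm of the charge, by 1.93% per unit of that logarithm. Fraction times charge then gives our row: 0.0278 M, 0.0413 M, 0.0546 M, 0.0809 M, 0.133 M. It rises all the way.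

A third objection stays open. The readings reach 0.0484 M of target, and they count all its forms, so a ceiling on free target above that cannot be read from them.

The forecast gives 0.028 M, 0.043 M, 0.058 M, 0.09 M, 0.152 M, rises all the way: “Free target therefore scales nearly with charge and rises throughout”.

The flask gives 0.0274 M, 0.0442 M, 0.0611 M, 0.0935 M, 0.132 M, rises all the way.

    initiator → 2 initiating radical (k = 7.41 × 10⁻⁵ s⁻¹)
    starting material + initiating radical → capped initiator + first chain carrier (k = 4.65 × 10⁵ M⁻¹ s⁻¹)
    partner + first chain carrier → target + second chain carrier (k = 1.10 × 10⁵ M⁻¹ s⁻¹)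
    starting material + second chain carrier → released group + first chain carrier (k = 1.51 × 10⁵ M⁻¹ s⁻¹)
    2 first chain carrier → ended chains (k = 1.60 × 10⁹ M⁻¹ s⁻¹)
    crystals ⇌ target, rate k6*(cs6 - [target]) while solid is left; crystals form when [target] > cs6 (solubility = 0.160 M, k = 0.0606 s⁻¹)
    solid reagent ⇌ partner, rate k7*(cs7 - [partner]) while solid is left; crystals form when [partner] > cs7 (solubility = 0.130 M, k = 8.53 × 10⁻⁴ s⁻¹)
    target ⇌ isomer of the product (K = 9.32, k = 7.96 × 10⁻⁵ s⁻¹)

Our row meets Tuesday's at 0.133 M against 0.132 M, but it parts from Thursday's at 0.0809 M against 0.0935 M. At the end, Tuesday's flask holds 5.89% of its solid reagent undissolved, and Thursday's holds 0%. Carried on at 0.0261 min⁻¹ from the ochre reading at 25.0 min, the unfilled fraction stands at 32.7% at 50 min, but Thursday's flask, charged at 0.12 M against ochre's 0.13 M, ends at 22.1%.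

The numbers in the tables were computed for substances that don't exist; the scatter is artificial.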